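## Analysis of the target

1. Oncostemonol B (9) is an open-chain bis-resorcinol. Ring A (C1'–C6') carries the chain at C1', an acetoxy group at C3' and a hydroxyl at C5'. Ring B (C1''–C6'') carries the chain at C1'' and hydroxyls at C3'' and C5''. The rings are joined by an unbranched chain C1–C16 whose only function is the Z double bond C8=C9 at its exact midpoint.
2. There is no stereocentre. The single stereochemical element is the Z geometry, which lies seven methylene groups from either ring. Nothing in the molecule can direct its formation, and an E isomer would be very hard to remove.
3. Without the acetyl group the two halves are identical and all four phenolic oxygens are equivalent, by symmetry and by free rotation about the aryl–CH2 bonds. The acetate on O3' is the only element that breaks the symmetry, and it sits some twenty bonds from ring B.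
4. The sensitive groups are three. The aryl acetate is cleaved or moved by bases and nucleophiles. The free phenols are prone to oxidation and acylation. The Z alkene is isomerised by reversible radical addition, acids and metal hydrides, which rules out hydrogenolysis and halogen-based aromatisation.
5. The difficulty is economy rather than complexity. A long featureless chain invites a long sequence of chain building, olefination and protecting-group steps for a small molecule.
6. The route is built on one feature. The fragment C1–C16 with its Z-C8=C9 bond is, atom for atom, C2–C17 of (Z)-octadec-9-enedioic acid (3), and C1' of ring A and C1'' of ring B stand where the two carboxyl carbons of 3 stand.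
7. Both bonds C1–C1' and C16–C1'' can therefore be made in one electrolysis that replaces each carboxyl group by an aryl group. The geometry is then bought and not made.

## Retrosynthetic reasoning

**9 to 6 (three acyl–oxygen bonds).**
- The target is read as the tetraacetate 6 that has to lose three acetyl groups, not as a tetraphenol that has to gain one.
- In 6 the symmetry is restored and the four acetates are equivalent. Loss of any three gives the same compound 9, so the only open question is how many are lost.
- The forward reaction runs through triacetate 7 and diacetate 8 and is stopped by the amount of nucleophile.
- The acetyl groups also serve as the phenol protection of the key step. No protecting group is used that is foreign to the target.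
- A plan that tells ring A from ring B earlier needs two different aryl building blocks. One of them would be a resorcinol with two different oxygen substituents, and making that from a symmetric resorcinol is itself statistical.

**6 to 4 and two molecules of 2 (bonds C1–C1' and C16–C1'').**
- Both aryl–CH2 bonds are cut in the same operation, each at the price of one carboxyl carbon of 4.
- A cut at C8=C9 would force the only stereochemical element to be made. A cut elsewhere in the chain gives fragments that are not sold.
- The cut at the chain ends leaves a chain that, with one more carbon at each end, is an oleochemical already holding the Z bond in the right place. It also leaves a ring that is a purchasable resorcinol.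
- The gain is the whole C28 skeleton from three pieces in one step, without olefination or chain extension.
- The forward reaction must form a primary radical at each chain end by reductive decarboxylation and pass it to an arylnickel species before it is reduced or dimerises. It must leave the alkene and four acetates alone. The first coupling gives 5, which reacts on in the same electrolysis.

**4 to 3 (two acyl–oxygen bonds).** The redox-active ester groups are traced back to the free diacid 3. The forward reaction is a twofold esterification under neutral conditions at two remote, independent carboxyl groups.

**2 to 1 (two acyl–oxygen bonds).** The aryl iodide 2 comes from the iodoresorcinol 1 by exhaustive acetylation, which poses no selectivity question.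

## Alternatives that were turned down

**Alternative 1:** the textbook disconnection, C8=C9 cut into a C8 ylide and a C8 aldehyde.
- *Forward key step:* the non-stabilised ylide from [8-(3,5-bis(methoxymethoxy)phenyl)octyl]triphenylphosphonium bromide A1 (NaHMDS, THF, −78 °C) would react with 8-[3-(tert-butyldimethylsilyloxy)-5-(methoxymethoxy)phenyl]octanal A2. The Wittig reaction would give (Z)-1-[3,5-bis(methoxymethoxy)phenyl]-16-[3-(tert-butyldimethylsilyloxy)-5-(methoxymethoxy)phenyl]hexadec-8-ene A3.
- *Merit:* this is the only plan that tells ring A from ring B without statistics at the end.
- *Why turned down:*
  - A1 and A2 are two different C8-aryl building blocks. Each needs its own aryl–alkyl bond formation, chain-end adjustment and protection.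
  - Ring A of A2 needs two different groups on a symmetric resorcinol, so the statistical step is moved and not removed.
  - Kinetic oxaphosphetane formation favours Z but not completely, and the minor geometry cannot be expected to separate in a chain with no polar group near the alkene.
  - An acetate cannot pass through ylide chemistry, so three more protecting-group operations follow A3.
  - The symmetry of the skeleton is thrown away, and the step count is several times that of the chosen route.

**Alternative 2:** C8=C9 again, but cut into two identical halves.
- *Forward key step:* Z-selective olefin homometathesis of 1,3-dimethoxy-5-(non-8-en-1-yl)benzene A4, with a Z-selective ruthenium or molybdenum alkylidene catalyst, would give (Z)-1,16-bis(3,5-dimethoxyphenyl)hexadec-8-ene A5 with extrusion of the terminal CH2 groups.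
- *Merit:* the symmetry is used.
- *Why turned down:*
  - The aryl–alkyl bond of A4 still has to be made first. The metathesis is thus an extra C–C bond formation whose only purpose is a double bond that can be bought geometrically pure.
  - Z selectivity is kinetic and erodes when A5 re-enters the catalytic cycle at high conversion.
  - Hydride-induced migration of the terminal alkene before metathesis would give chain-shortened homologues that cannot be separated.
  - The four methyl ethers of A5 need a strong Lewis acid or hot nucleophiles, and the hydrogen halide set free endangers the alkene.

**Alternative 3:** a cut inside rings A and B, following the presumed biosynthesis.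
- *Biosynthetic model:* an alkylresorcinol synthase extends a fatty acyl starter by three malonate units, closes the ring by a C2-to-C7 aldol reaction and loses the terminal carboxyl group. All eighteen carbons of 3 would be kept, C1' and C1'' being its carboxyl carbons.
- *Forward key step:* an activated derivative of 3 would acylate, at both ends, the dianion of 2,2-dimethyl-6-(2-oxopropyl)-4H-1,3-dioxin-4-one A6. This gives (Z)-1,24-bis(2,2-dimethyl-4-oxo-4H-1,3-dioxin-6-yl)tetracos-12-ene-2,4,21,23-tetraone A7. With mild base and then acid, A7 would undergo a twofold aldol condensation and dehydration to (Z)-5,5'-(hexadec-8-ene-1,16-diyl)bis(7-hydroxy-2,2-dimethyl-4H-benzo[d][1,3]dioxin-4-one) A8.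
- *Merit:* the aromatisation is redox-neutral and safe for the alkene, and its regiochemistry is fixed by the masked ester.
- *Why turned down:*
  - It builds a ring that can be bought.
  - A7 is more acidic than A6 and quenches the dianion, so a twofold Claisen acylation needs a large excess of A6.
  - Each ring of A8 carries an extra carboxyl carbon that must be removed by hot alkaline hydrolysis and decarboxylation before peracetylation could join the route at 6.
  - That is about twice the number of steps for the same intermediate.

Key step: step 3

Remark on the chemistry: 3 is taken to be the commercial fermentation product of oleic acid, sold as the geometrically pure Z isomer, and 1 is taken to be commercial.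

## Route

Step 1
Reactants: 1 5-iodobenzene-1,3-diol
Product: 2 5-iodo-1,3-phenylene diacetate
Conditions: Ac2O (2.5 equiv), pyridine, DMAP (cat.), CH2Cl2, 0 °C to rt
Reagents that add atoms: acetic anhydride CC(=O)OC(C)=O
Why: Exhaustive O-acetylation of a phenol under nucleophilic catalysis; both hydroxyl groups are equivalent and the C–I bond is inert. The acetates protect the phenols in step 3, and one of them is the acetate of the target.

Step 2
Reactants: 3 (Z)-octadec-9-enedioic acid
Product: 4 bis(1,3-dioxoisoindolin-2-yl) (Z)-octadec-9-enedioate
Conditions: N-hydroxyphthalimide (2.2 equiv), N,N'-diisopropylcarbodiimide (DIC, 2.2 equiv), DMAP (cat.), CH2Cl2, rt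
Reagents that add atoms: N-hydroxyphthalimide O=C1c2ccccc2C(=O)N1O
Why: Steglich-type carbodiimide esterification; the two carboxyl groups are equivalent and remote, so they react independently. The neutral conditions leave the Z alkene untouched.

Step 3
Reactants: 4 bis(1,3-dioxoisoindolin-2-yl) (Z)-octadec-9-enedioate; 2 5-iodo-1,3-phenylene diacetate
Product: 6 (Z)-1,16-bis(3,5-diacetoxyphenyl)hexadec-8-ene, via monoarylated ester 5 (not isolated)
Conditions: 2 (4 equiv), NiCl2·6H2O (40 mol %), 2,2'-bipyridine (40 mol %), AgNO3 (0.6 equiv), NMP, Mg anode, reticulated vitreous carbon cathode, undivided cell, constant current, ca. 5 F per mol of 4, rt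
Reagents that add atoms: none
Why: Twofold nickel-electrocatalytic decarboxylative arylation (reductive cross-electrophile coupling of a redox-active ester with an aryl iodide), the closest known reaction type being the same coupling of primary alkyl N-hydroxyphthalimide esters, those of unsaturated fatty acids included, with aryl iodides; here it is only run at both ends of one substrate. The cathode reduces the bipyridine complex of divalent nickel to low-valent nickel, which inserts into the C–I bond of 2 to give a divalent arylnickel species. Single-electron transfer to one phthalimide ester of 4 breaks the N–O bond, carbon dioxide leaves and a primary radical remains at C1; the arylnickel species captures it, and reductive elimination from the trivalent aryl(alkyl)nickel forms C1–C1' and gives 5, which enters the same cycle at its second ester to form C16–C1''. The monovalent nickel left behind is reduced again at the cathode, the magnesium anode delivers the electrons, and its cations bind the phthalimide and iodide anions. Silver deposited from AgNO3 on the carbon cathode should lower the working potential and keep radical formation in step with radical capture, which holds back dimerisation and simple reduction of the radical. The step closes no ring and creates no stereocentre: the Z geometry of C8=C9 is carried over from 3. The selectivity it needs is that the radical ignores the alkene, and the substrate secures this, since seven methylene groups separate radical and alkene, so that only eight- or nine-membered ring closures are open, far slower than capture by nickel, and no halogen atom or thiyl radical is present that could add reversibly and turn Z into E. Cross-coupling is favoured over biaryl formation by the excess of 2, whose two acetoxy groups speed up oxidative addition and lie far outside the potential window of the electrolysis.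

Step 4
Reactants: 6 (Z)-1,16-bis(3,5-diacetoxyphenyl)hexadec-8-ene
Product: 9 oncostemonol B, via triacetate 7 (not isolated), via diacetate 8 (not isolated)
Conditions: pyrrolidine (3.0 equiv, slow addition), THF, 0 °C; chromatography
Reagents that add atoms: none
Why: Aminolysis of aryl acetates (addition–elimination at the acyl carbon) is fast with a cyclic secondary amine at 0 °C and harmless to the alkene, and the amount of amine fixes how many acetyl groups leave. Because the four acetates of 6 are equivalent only one monoacetate can exist, and an acetate on a ring that still carries a second acetoxy group has the better leaving group, so the diacetylated rings should be trimmed first (6 to 7 to 8). The last cleavage (8 to 9) is favoured over further cleavage of 9 only by site statistics, so 9 has to be separated from its more and less acetylated neighbours, which differ from it by one free phenol each and can be returned to 6 under the conditions of step 1.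

## Compound list

1 | 5-iodobenzene-1,3-diol (5-iodoresorcinol) | Oc1cc(O)cc(I)c1 | starting material
2 | 5-iodo-1,3-phenylene diacetate | CC(=O)Oc1cc(I)cc(OC(C)=O)c1 | intermediate
3 | (Z)-octadec-9-enedioic acid | OC(=O)CCCCCCC/C=C\CCCCCCCC(=O)O | starting material
4 | bis(1,3-dioxoisoindolin-2-yl) (Z)-octadec-9-enedioate | O=C(CCCCCCC/C=C\CCCCCCCC(=O)ON1C(=O)c2ccccc2C1=O)ON3C(=O)c4ccccc4C3=O | intermediate
5 | 1,3-dioxoisoindolin-2-yl (Z)-17-(3,5-diacetoxyphenyl)heptadec-9-enoate | CC(=O)Oc1cc(OC(C)=O)cc(CCCCCCC/C=C\CCCCCCCC(=O)ON2C(=O)c3ccccc3C2=O)c1 | intermediate
6 | (Z)-1,16-bis(3,5-diacetoxyphenyl)hexadec-8-ene | CC(=O)Oc1cc(OC(C)=O)cc(CCCCCCC/C=C\CCCCCCCc2cc(OC(C)=O)cc(OC(C)=O)c2)c1 | intermediate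
7 | (Z)-1-(3,5-diacetoxyphenyl)-16-(3-acetoxy-5-hydroxyphenyl)hexadec-8-ene | CC(=O)Oc1cc(OC(C)=O)cc(CCCCCCC/C=C\CCCCCCCc2cc(O)cc(OC(C)=O)c2)c1 | intermediate
8 | (Z)-1,16-bis(3-acetoxy-5-hydroxyphenyl)hexadec-8-ene | CC(=O)Oc1cc(O)cc(CCCCCCC/C=C\CCCCCCCc2cc(O)cc(OC(C)=O)c2)c1 | intermediate
9 | oncostemonol B, (Z)-1-(3-acetoxy-5-hydroxyphenyl)-16-(3,5-dihydroxyphenyl)hexadec-8-ene | CC(=O)Oc1cc(O)cc(CCCCCCC/C=C\CCCCCCCc2cc(O)cc(O)c2)c1 | target

## Step count and uncertain steps

Total step count: 4. Longest linear sequence: 3 steps (3 to 4 to 6 to 9). The branch 1 to 2 joins in step 3.

**Step 3 (key step).**
- *What may go wrong:*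
  - Each chain end can be lost independently to reduction of the radical, to β-hydride elimination from the alkylnickel species or to radical dimerisation. Two ends must couple in the same molecule, so every such loss counts twice, and singly arylated chains would be close to 6 in polarity.
  - Nickel hydride formed by β-hydride elimination could erode the Z geometry.
  - Partial transfer of acetyl groups to the phthalimide anion would be harmless, since the crude product can be treated under the conditions of step 1.
- *Fallback, from 2 back to 6:* commercial dec-9-enoic acid is esterified as in step 2 to 1,3-dioxoisoindolin-2-yl dec-9-enoate F1. This is coupled once with 2 under the conditions of step 3 to give 5-(non-8-en-1-yl)-1,3-phenylene diacetate F2. After purification, F2 is dimerised by Z-selective olefin homometathesis (Z-selective Grubbs catalyst, the cyclometalated nitrato ruthenium alkylidene, THF, static vacuum) to 6.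
- *How the approach changes:* each molecule has to survive only one radical coupling, and the central alkene is made after the nickel chemistry instead of being carried through it.

**Step 4.**
- *What may go wrong:*
  - Over- and under-cleavage are the main risk. The last two acetates sit on rings that do not sense each other, so on purely statistical grounds not much more than half of the material can be at the monoacetate stage in one pass.
  - Amine-catalysed acetyl exchange between phenols can blur the kinetic bias of the earlier cleavages.
- *Fallback, from 6 back to 9:* exhaustive methanolysis (K2CO3 cat., MeOH, rt) gives (Z)-5,5'-(hexadec-8-ene-1,16-diyl)bis(benzene-1,3-diol) F3. This is acetylated from the other side by slow addition of Ac2O (1.0 equiv) in pyridine/CH2Cl2 at −20 °C.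
- *How the approach changes:* the acetate is built up instead of trimmed down. The main companion of 9 is then the very polar F3, which is easy to separate and to resubmit.

**Step 2.**
- *What may go wrong:* activation of the second carboxyl group may stay incomplete. The O-acylisourea may rearrange to the N-acylurea. The activated ester may hydrolyse on silica gel, and any monoester carried on would end as a singly arylated chain in step 3.
- *Fallback, from 3 back to 4:* (COCl)2 and DMF (cat.) in CH2Cl2 give (Z)-octadec-9-enedioyl dichloride F4. After evaporation it is treated with N-hydroxyphthalimide and Et3N in CH2Cl2 at 0 °C, and 4 is purified by crystallisation instead of chromatography.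

## Further compounds

F1 | step 3 | 1,3-dioxoisoindolin-2-yl dec-9-enoate | C=CCCCCCCCC(=O)ON1C(=O)c2ccccc2C1=O
F2 | step 3 | 5-(non-8-en-1-yl)-1,3-phenylene diacetate | C=CCCCCCCCc1cc(OC(C)=O)cc(OC(C)=O)c1
F3 | step 4 | (Z)-5,5'-(hexadec-8-ene-1,16-diyl)bis(benzene-1,3-diol) | Oc1cc(O)cc(CCCCCCC/C=C\CCCCCCCc2cc(O)cc(O)c2)c1
F4 | step 2 | (Z)-octadec-9-enedioyl dichloride | O=C(Cl)CCCCCCC/C=C\CCCCCCCC(=O)Cl
A1 | alternative 1 | [8-(3,5-bis(methoxymethoxy)phenyl)octyl]triphenylphosphonium bromide | COCOc1cc(CCCCCCCC[P+](c2ccccc2)(c2ccccc2)c2ccccc2)cc(OCOC)c1.[Br-]
A2 | alternative 1 | 8-[3-(tert-butyldimethylsilyloxy)-5-(methoxymethoxy)phenyl]octanal | O=CCCCCCCCc1cc(OCOC)cc(O[Si](C)(C)C(C)(C)C)c1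
A3 | alternative 1 | (Z)-1-[3,5-bis(methoxymethoxy)phenyl]-16-[3-(tert-butyldimethylsilyloxy)-5-(methoxymethoxy)phenyl]hexadec-8-ene | COCOc1cc(CCCCCCC/C=C\CCCCCCCc2cc(OCOC)cc(O[Si](C)(C)C(C)(C)C)c2)cc(OCOC)c1
A4 | alternative 2 | 1,3-dimethoxy-5-(non-8-en-1-yl)benzene | C=CCCCCCCCc1cc(OC)cc(OC)c1
A5 | alternative 2 | (Z)-1,16-bis(3,5-dimethoxyphenyl)hexadec-8-ene | COc1cc(OC)cc(CCCCCCC/C=C\CCCCCCCc2cc(OC)cc(OC)c2)c1
A6 | alternative 3 | 2,2-dimethyl-6-(2-oxopropyl)-4H-1,3-dioxin-4-one | CC(=O)CC1=CC(=O)OC(C)(C)O1
A7 | alternative 3 | (Z)-1,24-bis(2,2-dimethyl-4-oxo-4H-1,3-dioxin-6-yl)tetracos-12-ene-2,4,21,23-tetraone | CC1(C)OC(=O)C=C(CC(=O)CC(=O)CCCCCCC/C=C\CCCCCCCC(=O)CC(=O)CC2=CC(=O)OC(C)(C)O2)O1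
A8 | alternative 3 | (Z)-5,5'-(hexadec-8-ene-1,16-diyl)bis(7-hydroxy-2,2-dimethyl-4H-benzo[d][1,3]dioxin-4-one) | CC1(C)OC(=O)c2c(CCCCCCC/C=C\CCCCCCCc3cc(O)cc4OC(C)(C)OC(=O)c34)cc(O)cc2O1
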